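One sum in this flask can be counted before any rate is known. Under the proposed steps each target made spends one coupling partner, and target that turns into over-reaction product stays spent, so [target] + [over-reaction product] counts the partner used. Divide charged partner by charged substrate and you have the partner ceiling, 80.0%, the height that sum cannot pass, in percent of the substrate charged. Partner is the limiting reagent here, at 1.60 M against 2.0 M of substrate.

| flask | substrate | coupling partner | temperature | remark | time |
|---|---|---|---|---|---|
| dusk | 2 M | 1.6 M | 25 °C | the very flask that is asked about, followed so far |  |
| dawn | 1 M | 1.6 M | 31 °C | run made earlier |  |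
| flask | 2.0 M | 1.60 M | 25 °C |  | 4.0 min |

dusk run (percent of the substrate charged)

| time / min | target / % | substrate / % |
|---|---|---|
| 0.333 | 44.7 | 43.5 |
| 0.500 | 57.5 | 29.1 |
| 0.833 | 72.4 | 11.4 |
| 1.33 | 79.3 | 4.8 |
| 2.50 | 80.6 | 1.3 |
| 4.00 | 80.0 | 1.6 |

dawn run (percent of the substrate charged)

| time / s | target / % | substrate / % |
|---|---|---|
| 10.0 | 42.6 | 46.0 |
| 12.0 | 45.4 | 40.2 |
| 20.0 | 68.6 | 20.1 |
| 30.0 | 84.6 | 10.1 |
| 50.0 | 95.2 | 3.6 |
| 80.0 | 100.1 | 0 |

(each reading ± 1 percentage point)

- epsilon: at 4.0 min add coupling partner, 50.0% of the amount charged, then wait 8.0 min
- delta: change nothing and wait 8.0 min more
- theta: at 4.0 min raise the temperature by 20 K, then wait 8.0 min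
- zeta: at 4.0 min take out 90% of the target then present, then wait 8.0 min

- removed target is counted in
- what may be going on: substrate -> intermediate; coupling partner + intermediate -> target; target -> over-reaction product
- additions bring no volume worth counting

* target, in percent of the substrate first charged, at 4.0 min
* the option that brings most further target ("none" if no option brings more than 2 percentage points) (epsilon / delta / theta / zeta / none)
* target present, with what was taken out counted in, in percent of the substrate first charged, after theta
* target present, with what was taken out counted in, in percent of the substrate first charged, after zeta

Now build on the ceiling step by step. In the dusk run, which is this flask followed so far, substrate falls from 43.5% at 0.333 min to 11.4% at 0.833 min. That reads as a first-order constant of 2.68 /min, so 4.0 min holds about 15.5 half-lives, and the substrate reading there is 1.6%. The substrate charged stands above the partner charged, so target should stop at the ceiling. The last two readings, 80.6% and 80.0% with a scatter of 1 percentage point, stand there. You can commit to about 80.0% at 4.0 min, with the gap of 18.4% in the last reading held by intermediate and whatever over-reaction product has formed.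

The weak link is the claim that this stop is the ceiling and not some other stall. The dawn run reforges it: its partner ceiling is 160%, so there the substrate charge is the lower bound, and its target read 100.1% at 80.0 s, past the dusk stop, though that run differs from the dusk run in temperature as well as in substrate. So epsilon, which lifts the partner ceiling of this flask to 120%, above the substrate charged, is your option.

The forecast gives 80% and epsilon, with 76% after theta and 80% after zeta; of theta it says: “Heating cannot make target without partner and only risks some over-reaction, whose size is poorly known”.

The flask gives 79.0% and epsilon, which brings 17 points further target, with 58.4% after theta and 78.8% after zeta. The two part on theta, by 18 points.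

    substrate → intermediate (k = 0.0430 /s, Ea = 74.0 kJ/mol)
    coupling partner + intermediate → target (k = 0.170 /M/s, Ea = 39.0 kJ/mol)
    target → over-reaction product (k = 5.80 × 10⁻⁵ /s, Ea = 94.0 kJ/mol)
    (constants at 25 °C)

This flask has not come to rest. At 4.00 min the partner stands at 0%, and target plus over-reaction product makes 80.0%, the ceiling of 80.0%. At 40.0 min that sum is still 80.0% and intermediate still 20.0%, but the sum has changed its make-up: target is down to 69.7% and over-reaction product up to 10.3%. The half-life of target by that step, 200 min, is long against 4.0 min, and over-reaction product stood at 0.999% at 4.00 min.

Take the neighbour flask with 0.96 M of partner: its ceiling is 48.0%. It gives 47.4% target and 0.618% over-reaction product at 4.00 min, with 52.0% as intermediate.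

All runs are simulated with made-up constants; scatter was added.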